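**Retrosynthetic overview**

- Sophoranone comes from its 7,4'-bis-MOM ether, masked at C4 as an N-tert-butanesulfinyl ketimine, by one acid treatment; rings A and B come from the starting materials and ring C is the only ring built.
- Ring C is cut at C2–C3 (aldol) and at O1–C8a (aryl ether), and the C8–prenyl bond is cut with them. This gives fragment A (chiral sulfinyl ketimine of 2-triflyloxy-3-iodo-4-MOMO-acetophenone), fragment B (4-MOMO-3,5-diprenylbenzaldehyde) and prenyl bromide.
- Enabling feature: on ring A the ether oxygen O1 (on C8a) and a prenyl group (on C8) sit on neighbouring carbons, flanked by the C7 oxygen and by C4a, which carries C4. This is the footprint of a C8–C8a aryne, and the aldol oxygen on C2 lies six atoms from C8a (O1–C2–C3–C4–C4a–C8a).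
- Fragment A is made from 2,4-dihydroxyacetophenone (C3 iodination, 4-O-MOM, 2-O-triflate, sulfinyl imine); fragment B from 4-bromophenol (double ortho-prenylation, MOM ether, formylation).
- Ring order: A and B preformed, ring C closed in the key step, and C2 set in the same step by the sulfur auxiliary.

Key step: step 8

Remark: flavanone numbering is used throughout (O1, C2, C3, C4, C4a, C5 to C8, C8a; ring B primed); MOM = methoxymethyl, Tf = trifluoromethanesulfonyl, prenyl = 3-methylbut-2-en-1-yl.

Assumption: the sulfinyl group is taken to control C2 in the magnesium metalloenamine aldol; the enantiomer of 2-methylpropane-2-sulfinamide used in step 7 is chosen to deliver the 2S carbinol.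

**Route**

Step 1
Reactants: 1 4-bromophenol
Product: 2 4-bromo-2,6-bis(3-methylbut-2-en-1-yl)phenol
Conditions: NaH (2.2 equiv), prenyl bromide (2.2 equiv), toluene, 0 °C → rt
Reagents that add atoms: prenyl bromide (1-bromo-3-methylbut-2-ene), CC(C)=CCBr
Why: C-allylation of a sodium phenoxide in a non-polar medium, where the tight ion pair shields oxygen and the blocked para position leaves only the two ortho carbons, should give the 2,6-diprenylphenol after tautomerisation.

Step 2
Reactants: 2 4-bromo-2,6-bis(3-methylbut-2-en-1-yl)phenol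
Product: 3 5-bromo-2-(methoxymethoxy)-1,3-bis(3-methylbut-2-en-1-yl)benzene
Conditions: NaH, MOMCl, THF/DMF, 0 °C → rt
Reagents that add atoms: chloromethyl methyl ether (MOMCl), COCCl
Why: Williamson-type O-alkylation of the hindered phenoxide with the small, highly reactive chloromethyl ether should be clean and gives an acetal that survives organolithium and Grignard reagents.

Step 3
Reactants: 3 5-bromo-2-(methoxymethoxy)-1,3-bis(3-methylbut-2-en-1-yl)benzene
Product: 4 4-(methoxymethoxy)-3,5-bis(3-methylbut-2-en-1-yl)benzaldehyde (fragment B)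
Conditions: n-BuLi, THF, –78 °C; DMF, –78 °C → rt; H2O
Reagents that add atoms: N,N-dimethylformamide, CN(C)C=O
Why: Bromine–lithium exchange is faster at –78 °C than deprotonation of the doubly activated benzylic-allylic CH2 groups, and the aryllithium is formylated by DMF (Bouveault aldehyde synthesis).

Step 4
Reactants: 5 1-(2,4-dihydroxyphenyl)ethan-1-one (2,4-dihydroxyacetophenone)
Product: 6 1-(2,4-dihydroxy-3-iodophenyl)ethan-1-one
Conditions: I2, HIO3, EtOH/H2O, rt
Reagents that add atoms: iodine, II; iodic acid, O[I](=O)=O
Why: Electrophilic aromatic iodination (5 ArH + 2 I2 + HIO3 → 5 ArI + 3 H2O) should go to C3 between the two hydroxyl groups, because the hydrogen-bonded 2-hydroxy ketone fixes the reactive double bond between C2 and C3, and any 5-iodo isomer would be removed by crystallisation.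

Step 5
Reactants: 6 1-(2,4-dihydroxy-3-iodophenyl)ethan-1-one
Product: 7 1-[2-hydroxy-3-iodo-4-(methoxymethoxy)phenyl]ethan-1-one
Conditions: MOMCl (1.1 equiv), K2CO3, acetone, 0 °C → rt
Reagents that add atoms: chloromethyl methyl ether (MOMCl), COCCl
Why: Williamson-type O-alkylation should take only the 4-hydroxyl, which is the more acidic one and is free, while the 2-hydroxyl is tied up in the hydrogen bond to the acetyl group and does not react with a weak base.

Step 6
Reactants: 7 1-[2-hydroxy-3-iodo-4-(methoxymethoxy)phenyl]ethan-1-one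
Product: 8 6-acetyl-2-iodo-3-(methoxymethoxy)phenyl trifluoromethanesulfonate
Conditions: Tf2O, pyridine, CH2Cl2, –20 → 0 °C
Reagents that add atoms: trifluoromethanesulfonic anhydride, O=S(=O)(OS(=O)(=O)C(F)(F)F)C(F)(F)F
Why: O-sulfonylation of the remaining phenol under buffered conditions that leave the MOM acetal intact puts the nucleofuge on C8a next to the C8 iodide, the 1,2-pattern needed for aryne release.

Step 7
Reactants: 8 6-acetyl-2-iodo-3-(methoxymethoxy)phenyl trifluoromethanesulfonate
Product: 9 2-iodo-3-(methoxymethoxy)-6-{(1E)-1-[(tert-butylsulfinyl)imino]ethyl}phenyl trifluoromethanesulfonate (fragment A)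
Conditions: t-BuS(O)NH2 (whichever enantiomer leads to the 2S series in step 8), Ti(OEt)4, THF, 65 °C
Reagents that add atoms: 2-methylpropane-2-sulfinamide, CC(C)(C)S(=O)N
Why: Ti(OEt)4-mediated condensation of an aryl methyl ketone with tert-butanesulfinamide (N-sulfinyl ketimine formation) should give the E imine, which masks the ketone against Grignard reagents and carries the stereocontrolling sulfur centre.

Step 8
Reactants: 9 fragment A (N-sulfinyl ketimine); 4 fragment B (aldehyde)
Product: 15 N-[(2S,4E)-7-(methoxymethoxy)-2-[4-(methoxymethoxy)-3,5-bis(3-methylbut-2-en-1-yl)phenyl]-8-(3-methylbut-2-en-1-yl)-2,3-dihydro-4H-chromen-4-ylidene]-2-methylpropane-2-sulfinamide, via bromomagnesium metalloenamine 10 (not isolated), via bromomagnesium aldolate 11 (not isolated), via C8-magnesiated aryl triflate 12 (not isolated), via C8–C8a aryne 13 (not isolated), via C8-arylmagnesium chromanimine 14 (not isolated)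
Conditions: LiN(i-Pr)2, THF, –78 °C; MgBr2·OEt2; 4, –78 °C; i-PrMgCl·LiCl (1.1 equiv), –78 → –40 °C; CuBr·SMe2 (20 mol %), prenyl bromide, –40 → 0 °C; aq NH4Cl
Reagents that add atoms: prenyl bromide (1-bromo-3-methylbut-2-ene), CC(C)=CCBr
Why: Proposed new method: the magnesium metalloenamine of 9 adds to aldehyde 4 through a closed, magnesium-bridged six-membered chair transition state (closest known reaction type: diastereoselective aldol addition of N-tert-butanesulfinyl ketimine metalloenamines to aldehydes), which forms C2–C3 and sets C2 as S under control of the sulfur stereocentre. Iodine–magnesium exchange at C8 then expels the neighbouring triflate and unmasks a C8–C8a aryne, and the aldolate oxygen, held six atoms away, adds to C8a (6-exo-dig closure of ring C; closest known reaction type: intramolecular alkoxide addition to arynes), so that O1–C8a is formed at low temperature before retro-aldol can erode C2. The side of addition is fixed twice: the tether can only reach C8a, and the inductively withdrawing C7 OMOM group polarises the aryne so that the nucleophile enters meta to it and the negative charge develops on C8 next to that oxygen. The C8 arylmagnesium so formed, chelated by the MOM group, should be allylated by prenyl bromide at its unsubstituted terminus under CuBr·SMe2 catalysis (closest known reaction type: copper-catalysed coupling of aryl Grignard reagents with prenyl halides), which installs the 8-prenyl group as a third bond in the same flask. The step needs exchange at the C–I bond to be faster than attack of i-PrMgCl on C=N or on sulfur (secured by the flanking OTf and OMOM groups and by –78 °C), triflate loss to be faster than 1,3-sulfonyl migration, and capture of the aryne by the internal alkoxide to be faster than by any external nucleophile (secured by the six-membered tether).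

Step 9
Reactants: 15 N-sulfinyl ketimine of the bis-MOM flavanone
Product: 17 sophoranone, (2S)-7-hydroxy-2-[4-hydroxy-3,5-bis(3-methylbut-2-en-1-yl)phenyl]-8-(3-methylbut-2-en-1-yl)-2,3-dihydro-4H-chromen-4-one, via bis-MOM flavanone 16 (not isolated)
Conditions: HCl (3 M aq), MeOH/THF, 0 °C → rt
Reagents that add atoms: water, O
Why: Acid solvolysis should cleave the N–S bond and hydrolyse the resulting iminium to the C4 ketone, then exchange both MOM acetals with methanol, and C2 is not scrambled because no base is present to open ring C through the C3 enolate.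

**Compound list**

1 | 4-bromophenol | Oc1ccc(Br)cc1 | starting material
2 | 4-bromo-2,6-bis(3-methylbut-2-en-1-yl)phenol | CC(C)=CCc1cc(Br)cc(CC=C(C)C)c1O | intermediate
3 | 5-bromo-2-(methoxymethoxy)-1,3-bis(3-methylbut-2-en-1-yl)benzene | CC(C)=CCc1cc(Br)cc(CC=C(C)C)c1OCOC | intermediate
4 | 4-(methoxymethoxy)-3,5-bis(3-methylbut-2-en-1-yl)benzaldehyde | CC(C)=CCc1cc(C=O)cc(CC=C(C)C)c1OCOC | intermediate
5 | 1-(2,4-dihydroxyphenyl)ethan-1-one | CC(=O)c1ccc(O)cc1O | starting material
6 | 1-(2,4-dihydroxy-3-iodophenyl)ethan-1-one | CC(=O)c1ccc(O)c(I)c1O | intermediate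
7 | 1-[2-hydroxy-3-iodo-4-(methoxymethoxy)phenyl]ethan-1-one | CC(=O)c1ccc(OCOC)c(I)c1O | intermediate
8 | 6-acetyl-2-iodo-3-(methoxymethoxy)phenyl trifluoromethanesulfonate | CC(=O)c1ccc(OCOC)c(I)c1OS(=O)(=O)C(F)(F)F | intermediate
9 | 2-iodo-3-(methoxymethoxy)-6-{(1E)-1-[(tert-butylsulfinyl)imino]ethyl}phenyl trifluoromethanesulfonate (one enantiomer; sulfur stereocentre left unspecified in the SMILES of the sulfinamide and of 9 to 15) | C/C(=N\S(=O)C(C)(C)C)c1ccc(OCOC)c(I)c1OS(=O)(=O)C(F)(F)F | intermediate
10 | bromomagnesium metalloenamine of 9 (N-magnesiated N-sulfinyl enamide) | C=C(N([Mg]Br)S(=O)C(C)(C)C)c1ccc(OCOC)c(I)c1OS(=O)(=O)C(F)(F)F | intermediate (not isolated)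
11 | bromomagnesium (S)-aldolate: β-alkoxide N-sulfinyl ketimine with C8 iodide and C8a triflate | CC(C)=CCc1cc([C@@H](O[Mg]Br)C/C(=N\S(=O)C(C)(C)C)c2ccc(OCOC)c(I)c2OS(=O)(=O)C(F)(F)F)cc(CC=C(C)C)c1OCOC | intermediate (not isolated)
12 | C8-chloromagnesio aryl triflate derived from 11 | CC(C)=CCc1cc([C@@H](O[Mg]Br)C/C(=N\S(=O)C(C)(C)C)c2ccc(OCOC)c([Mg]Cl)c2OS(=O)(=O)C(F)(F)F)cc(CC=C(C)C)c1OCOC | intermediate (not isolated)
13 | C8–C8a aryne carrying the (S)-aldolate side chain | CC(C)=CCc1cc([C@@H](O[Mg]Br)C/C(=N\S(=O)C(C)(C)C)C2=CC=C(OCOC)C#C2)cc(CC=C(C)C)c1OCOC | intermediate (not isolated)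
14 | (2S)-8-bromomagnesio-7-(methoxymethoxy)-2-aryl-chroman-4-imine, N-sulfinyl | CC(C)=CCc1cc([C@@H]2C/C(=N\S(=O)C(C)(C)C)c3ccc(OCOC)c([Mg]Br)c3O2)cc(CC=C(C)C)c1OCOC | intermediate (not isolated)
15 | N-[(2S,4E)-7-(methoxymethoxy)-2-[4-(methoxymethoxy)-3,5-bis(3-methylbut-2-en-1-yl)phenyl]-8-(3-methylbut-2-en-1-yl)-2,3-dihydro-4H-chromen-4-ylidene]-2-methylpropane-2-sulfinamide | CC(C)=CCc1cc([C@@H]2C/C(=N\S(=O)C(C)(C)C)c3ccc(OCOC)c(CC=C(C)C)c3O2)cc(CC=C(C)C)c1OCOC | intermediate
16 | (2S)-7-(methoxymethoxy)-2-[4-(methoxymethoxy)-3,5-bis(3-methylbut-2-en-1-yl)phenyl]-8-(3-methylbut-2-en-1-yl)-2,3-dihydro-4H-chromen-4-one | CC(C)=CCc1cc([C@@H]2CC(=O)c3ccc(OCOC)c(CC=C(C)C)c3O2)cc(CC=C(C)C)c1OCOC | intermediate (not isolated)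
17 | sophoranone, (2S)-7-hydroxy-2-[4-hydroxy-3,5-bis(3-methylbut-2-en-1-yl)phenyl]-8-(3-methylbut-2-en-1-yl)-2,3-dihydro-4H-chromen-4-one | CC(C)=CCc1cc([C@@H]2CC(=O)c3ccc(O)c(CC=C(C)C)c3O2)cc(CC=C(C)C)c1O | target

**Totals**

Total step count: 9. Longest linear sequence: 6 steps (steps 4 to 9, from 2,4-dihydroxyacetophenone).

**Steps most likely to fail, with fallbacks**

Step 8 (bears the label). What may go wrong: retro-aldol of the magnesium aldolate before the aryne is released; transfer of the triflyl group to the aza-enolate or 1,3-sulfonyl migration instead of triflate loss; attack of the Grignard reagent on the ketimine; poor facial selectivity of the aldol with the hindered aldehyde; allylation at the wrong terminus of the prenyl unit.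

Fallback by known chemistry only: it sets out from bromide 3 and iodoketone 7 and comes back to the route at 16.
- Bromide 3 is lithiated (n-BuLi, –78 °C) and quenched with B(Oi-Pr)3 and aqueous acid to give [4-(methoxymethoxy)-3,5-bis(3-methylbut-2-en-1-yl)phenyl]boronic acid F1.
- Iodoketone 7 is prenylated by Stille coupling with tributyl(3-methylbut-2-enyl)stannane and Pd(PPh3)4 in DMF to give 1-[2-hydroxy-4-(methoxymethoxy)-3-(3-methylbut-2-en-1-yl)phenyl]ethan-1-one F2.
- Condensation of F2 with Me2NCH(OMe)2 gives (2E)-3-(dimethylamino)-1-[2-hydroxy-4-(methoxymethoxy)-3-(3-methylbut-2-en-1-yl)phenyl]prop-2-en-1-one F3.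
- F3 closes on silica gel or in dilute acetic acid, with loss of dimethylamine, to 7-(methoxymethoxy)-8-(3-methylbut-2-en-1-yl)-4H-chromen-4-one F4.
- Enantioselective 1,4-addition of F1 to F4 with Pd(OCOCF3)2 and the enantiomer of the tert-butyl pyridine–oxazoline ligand that gives the 2S product (a known route to flavanones that needs no base and so does not open ring C) should give 16, which is carried through the acid treatment of step 9.

Step 9. What may go wrong: acid-promoted ionisation of the benzylic C2–O1 bond, helped by the electron-rich ring B, with loss of configuration; protonation of a prenyl olefin and closure onto the neighbouring phenol to a dimethylchroman; incomplete cleavage of the hindered 4'-MOM ether.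

Fallback: it sets out from 15 and comes back at the target 17, and no compound outside the list is made (F0). The two unmasking events are separated and the MOM cleavage is changed from protic solvolysis to Lewis acid/thiol transacetalisation. The ketimine alone is hydrolysed with 1 M aqueous HCl in THF at 0 °C for a short time and 16 is isolated; both MOM ethers are then removed with ZnBr2 and n-PrSH in CH2Cl2 at 0 °C, conditions under which neither the C2–O1 bond nor the prenyl olefins should be protonated.

Step 1. What may go wrong: O-alkylation competing with C-alkylation, and stopping at the mono-prenyl stage or over-alkylation to dienones, in the heterogeneous phenoxide reaction.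

Fallback: it sets out from 1 and comes back at 2, building each prenyl group by an aromatic Claisen rearrangement instead of direct C-alkylation.
- Phenol 1 is converted with tert-butyl 2-methylbut-3-en-2-yl carbonate and Pd(PPh3)4 (Tsuji–Trost O-allylation) into 1-bromo-4-[(2-methylbut-3-en-2-yl)oxy]benzene F5.
- Aromatic Claisen rearrangement of F5 (Eu(fod)3, CHCl3, 60 °C, or heat in N,N-diethylaniline) should give 4-bromo-2-(3-methylbut-2-en-1-yl)phenol F6.
- The same O-allylation of F6 gives 4-bromo-1-[(2-methylbut-3-en-2-yl)oxy]-2-(3-methylbut-2-en-1-yl)benzene F7, and a second Claisen rearrangement to the remaining ortho position gives 2.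

**Further compounds**

F1 | step 8 | [4-(methoxymethoxy)-3,5-bis(3-methylbut-2-en-1-yl)phenyl]boronic acid | CC(C)=CCc1cc(B(O)O)cc(CC=C(C)C)c1OCOC
F2 | step 8 | 1-[2-hydroxy-4-(methoxymethoxy)-3-(3-methylbut-2-en-1-yl)phenyl]ethan-1-one | CC(=O)c1ccc(OCOC)c(CC=C(C)C)c1O
F3 | step 8 | (2E)-3-(dimethylamino)-1-[2-hydroxy-4-(methoxymethoxy)-3-(3-methylbut-2-en-1-yl)phenyl]prop-2-en-1-one | CN(C)/C=C/C(=O)c1ccc(OCOC)c(CC=C(C)C)c1O
F4 | step 8 | 7-(methoxymethoxy)-8-(3-methylbut-2-en-1-yl)-4H-chromen-4-one | O=c1ccoc2c(CC=C(C)C)c(OCOC)ccc12
F0 | step 9 | none | none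
F5 | step 1 | 1-bromo-4-[(2-methylbut-3-en-2-yl)oxy]benzene | C=CC(C)(C)Oc1ccc(Br)cc1
F6 | step 1 | 4-bromo-2-(3-methylbut-2-en-1-yl)phenol | CC(C)=CCc1cc(Br)ccc1O
F7 | step 1 | 4-bromo-1-[(2-methylbut-3-en-2-yl)oxy]-2-(3-methylbut-2-en-1-yl)benzene | C=CC(C)(C)Oc1ccc(Br)cc1CC=C(C)C
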